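**Retrosynthetic overview**
1. The (Z)-butylidene butenolide is made last: Ag(I) 5-exo-dig lactonisation of the cis-enynoic acid 28, which comes from enol-triflate carbonylation and a Sonogashira coupling on a diosphenol triflate.
2. The diosphenol comes from a cis-diol on the two future butenolide ring carbons, carried as an acetonide from the arene dihydroxylation.
3. The spiro-phthalide comes from convex-face addition of an ortho-ester aryl Grignard to the endo-propyl cyclobutanone 13, followed by lactonisation.
4. The cyclobutanone comes from dichloroketene [2+2] on diene acetonide 3 (anti to the dioxolane), dehalogenation, aldol condensation with propanal and convex-face hydrogenation.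
5. Absolute configuration comes from enzymatic cis-dihydroxylation of bromobenzene. Ring order: six-membered carbocycle (from the arene) → cyclobutanone → spiro-phthalide → butenolide.

**Assumption and conventions**
- The target SMILES is read as drawn: the three cyclobutane hydrogens and the phthalide aryl lie on one face; the lactone oxygen, the propyl group and the six-membered ring lie on the other; the butylidene is Z.
- Intermediates use bicyclo[4.2.0]octane locants: C1/C6 = ring fusion, C7 = cyclobutanone (later spiro) carbon, C8 = its other neighbour (propyl carbon), C5 (next to C6) and C4 = the oxygenated carbons that become the butenolide ring-fusion carbons.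
- "exo" = convex face (face of the ring-fusion hydrogens); "endo" = face of the six-membered ring.
- Absolute configuration of each compound is defined by its SMILES.

**Route**

Step 1
Reactants: 1 bromobenzene
Product: 2 (1S,2S)-3-bromocyclohexa-3,5-diene-1,2-diol
Conditions: E. coli JM109(pDTG601) whole cells expressing toluene dioxygenase, air (O2), glucose, phosphate buffer pH 7, 35 °C (NADH recycled in vivo)
Reagents that add atoms: dioxygen, O=O
Why: Toluene dioxygenase, a Rieske non-haem-iron arene cis-dihydroxylating dioxygenase (oxidoreductase), adds both atoms of O2 to one enantiotopic face of the 2,3-bond; this enzymatic asymmetric dihydroxylation sets the first two stereocentres (>99% ee) from an achiral arene.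

Step 2
Reactants: 2 (1S,2S)-3-bromocyclohexa-3,5-diene-1,2-diol
Product: 3 (3aS,7aS)-4-bromo-2,2-dimethyl-3a,7a-dihydro-1,3-benzodioxole
Conditions: Me2C(OMe)2, cat. TsOH, acetone, 0 °C to rt; used at once
Reagents that add atoms: 2,2-dimethoxypropane, COC(C)(C)OC
Why: Acid-catalysed transketalisation (acetonide formation) of the cis-diol blocks one face of the diene without touching a stereocentre.

Step 3
Reactants: 3 bromodiene acetonide; 4 trichloroacetyl chloride
Product: 6 3-bromo-8,8-dichloro-4,5-(isopropylidenedioxy)bicyclo[4.2.0]oct-2-en-7-one (cis-fused; dioxolane anti to the cyclobutanone), via dichloroketene 5 (not isolated)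
Conditions: Cl3CCOCl, Zn–Cu, DME, Et2O, rt, slow addition
Reagents that add atoms: trichloroacetyl chloride (4), ClC(=O)C(Cl)(Cl)Cl
Why: Ketene–diene [2+2] cycloaddition at the unsubstituted double bond, with the ketene carbonyl carbon bonding to the free diene terminus (next to the C–O carbon) and approach anti to the dioxolane; this sets both ring-fusion stereocentres cis.

Step 4
Reactants: 6 dichlorocyclobutanone
Product: 7 4,5-(isopropylidenedioxy)bicyclo[4.2.0]oct-2-en-7-one (cis-fused; dioxolane anti)
Conditions: Bu3SnH (3.5 equiv), AIBN (cat.), PhMe, 90 °C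
Reagents that add atoms: none
Why: Radical-chain tin hydride dehalogenation removes both α-keto chlorines and the vinyl bromide; no stereocentre is affected.

Step 5
Reactants: 7 cyclobutanone; 8 propanal
Product: 10 8-(1-hydroxypropyl)-4,5-(isopropylidenedioxy)bicyclo[4.2.0]oct-2-en-7-one (mixture at C8 and the carbinol carbon), via lithium enolate 9 (not isolated)
Conditions: LDA, THF, −78 °C; EtCHO; AcOH quench at −78 °C
Reagents that add atoms: propanal (8), CCC=O
Why: Directed aldol addition; kinetic deprotonation occurs at the C8 methylene and not at the ring-fusion CH, and both new centres are erased in steps 6–7.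

Step 6
Reactants: 10 aldol adduct
Product: 12 (E)-4,5-(isopropylidenedioxy)-8-propylidenebicyclo[4.2.0]oct-2-en-7-one, via mesylate 11 (not isolated)
Conditions: MsCl, Et3N, CH2Cl2, 0 °C; then DBU, rt
Reagents that add atoms: none
Why: Mesylation and E1cB elimination complete the aldol condensation to the conjugated alkylidene cyclobutanone.

Step 7
Reactants: 12 propylidene enone
Product: 13 4,5-(isopropylidenedioxy)-8-endo-propylbicyclo[4.2.0]octan-7-one
Conditions: H2 (1 atm), 10% Pd/C, EtOAc, rt
Reagents that add atoms: none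
Why: Heterogeneous catalytic hydrogenation delivers H2 syn to the exocyclic enone from the convex face, so the propyl group ends endo (cis to the six-membered ring), which sets C8; the ring alkene is saturated at the same time.

Step 8
Reactants: 13 endo-propyl cyclobutanone; 14 methyl 2-iodobenzoate
Product: 17 4,5-(isopropylidenedioxy)-8-endo-propyl-3'H-spiro[bicyclo[4.2.0]octane-7,1'-isobenzofuran]-3'-one (aryl exo; lactone O endo), via arylmagnesium chloride 15 (not isolated), via magnesium alkoxide 16 (not isolated)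
Conditions: 14, iPrMgCl·LiCl, THF, −40 °C; then 13, LaCl3·2LiCl, −40 to 0 °C; then rt
Reagents that add atoms: methyl 2-iodobenzoate (14), COC(=O)c1ccccc1I
Why: Iodine–magnesium exchange, then Grignard 1,2-addition to the strained ketone from the convex face (anti to the endo-propyl group and the six-membered ring) sets the spiro centre with aryl exo and O endo; the alkoxide then lactonises onto the ortho ester to give the phthalide.

Step 9
Reactants: 17 spiro-phthalide acetonide
Product: 18 4,5-dihydroxy-8-endo-propyl-3'H-spiro[bicyclo[4.2.0]octane-7,1'-isobenzofuran]-3'-one (cis-diol)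
Conditions: AcOH–H2O (4:1), 50 °C
Reagents that add atoms: none
Why: Acid-catalysed acetal hydrolysis; the phthalide is stable to aqueous acid.

Step 10
Reactants: 18 cis-diol
Product: 20 4-hydroxy-8-endo-propyl-3'H-spiro[bicyclo[4.2.0]oct-3-ene-7,1'-isobenzofuran]-3',5-dione (diosphenol), via α-diketone 19 (not isolated)
Conditions: IBX (3 equiv), DMSO, rt
Reagents that add atoms: none
Why: Hypervalent-iodine (IBX) oxidation converts the vic-diol to the 1,2-dione without C–C cleavage; the dione enolises away from the ring fusion, and the two auxiliary stereocentres are removed.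

Step 11
Reactants: 20 diosphenol
Product: 21 5-oxo-enol triflate: 3',5-dioxo-8-endo-propyl-3'H-spiro[bicyclo[4.2.0]oct-3-ene-7,1'-isobenzofuran]-4-yl trifluoromethanesulfonate
Conditions: Tf2O, pyridine, CH2Cl2, −78 to 0 °C
Reagents that add atoms: triflic anhydride, O=S(=O)(OS(=O)(=O)C(F)(F)F)C(F)(F)F
Why: O-Sulfonylation of the acidic enol gives the α-triflyloxy enone as a cross-coupling handle.

Step 12
Reactants: 21 α-triflyloxy enone; 22 pent-1-yne
Product: 23 4-(pent-1-yn-1-yl)-8-endo-propyl-3'H-spiro[bicyclo[4.2.0]oct-3-ene-7,1'-isobenzofuran]-3',5-dione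
Conditions: PdCl2(PPh3)2 (5 mol %), CuI (10 mol %), iPr2NH, THF, rt
Reagents that add atoms: pent-1-yne (22), CCCC#C
Why: Sonogashira coupling of the electron-poor enol triflate at room temperature; the mild amine base limits enolisation at the ring-fusion CH.

Step 13
Reactants: 23 alkynyl enone
Product: 25 3'-oxo-4-(pent-1-yn-1-yl)-8-endo-propyl-3'H-spiro[bicyclo[4.2.0]oct-4-ene-7,1'-isobenzofuran]-5-yl trifluoromethanesulfonate, via lithium enolate 24 (not isolated)
Conditions: L-Selectride, THF, −78 °C; then PhNTf2, −78 to 0 °C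
Reagents that add atoms: N-phenylbis(trifluoromethanesulfonimide), O=S(=O)(N(c1ccccc1)S(=O)(=O)C(F)(F)F)C(F)(F)F
Why: Conjugate (1,4) hydride reduction of the β-unsubstituted cyclohexenone gives the regiodefined enolate, and O-triflation gives the tetrasubstituted enol triflate; the lactone is inert at −78 °C.

Step 14
Reactants: 25 dienyne triflate; 26 carbon monoxide
Product: 27 2-(trimethylsilyl)ethyl 3'-oxo-4-(pent-1-yn-1-yl)-8-endo-propyl-3'H-spiro[bicyclo[4.2.0]oct-4-ene-7,1'-isobenzofuran]-5-carboxylate
Conditions: CO (1 atm), Pd(OAc)2 (10 mol %), dppf, Et3N, TMSCH2CH2OH (5 equiv), DMF, 60 °C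
Reagents that add atoms: carbon monoxide (26), [C-]#[O+]; 2-(trimethylsilyl)ethanol, C[Si](C)(C)CCO
Why: Pd-catalysed alkoxycarbonylation of the enol triflate places the carboxyl carbon cis to the alkyne on the tetrasubstituted alkene.

Step 15
Reactants: 27 TMSE ester
Product: 28 3'-oxo-4-(pent-1-yn-1-yl)-8-endo-propyl-3'H-spiro[bicyclo[4.2.0]oct-4-ene-7,1'-isobenzofuran]-5-carboxylic acid
Conditions: TBAF, THF, 0 °C to rt; then 1 M HCl to pH 3
Reagents that add atoms: none
Why: Fluoride-induced β-elimination of the silylethyl ester frees the acid without hydroxide, so the phthalide stays closed.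

Step 16
Reactants: 28 cis-enynoic acid
Product: 29 target CNP0248594.2
Conditions: AgNO3 (10 mol %), acetone, rt, dark
Reagents that add atoms: none
Why: Ag(I)-catalysed 5-exo-dig lactonisation (anti-oxymetalation, then protodemetalation) of the (Z)-2-en-4-ynoic acid gives the γ-alkylidene butenolide with Z geometry (propyl syn to the ring oxygen).

**Compound list**
1 | bromobenzene | Brc1ccccc1 | starting material
2 | (1S,2S)-3-bromocyclohexa-3,5-diene-1,2-diol | O[C@H]1C=CC=C(Br)[C@H]1O | intermediate
3 | (3aS,7aS)-4-bromo-2,2-dimethyl-3a,7a-dihydro-1,3-benzodioxole | CC1(C)O[C@H]2C=CC=C(Br)[C@H]2O1 | intermediate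
4 | trichloroacetyl chloride | ClC(=O)C(Cl)(Cl)Cl | starting material
5 | dichloroketene (not isolated) | ClC(Cl)=C=O | intermediate
6 | 3-bromo-8,8-dichloro-4,5-(isopropylidenedioxy)bicyclo[4.2.0]oct-2-en-7-one, cis-fused, dioxolane anti to the four-membered ring | CC1(C)O[C@H]2[C@@H]3C(=O)C(Cl)(Cl)[C@@H]3C=C(Br)[C@H]2O1 | intermediate
7 | 4,5-(isopropylidenedioxy)bicyclo[4.2.0]oct-2-en-7-one, cis-fused, dioxolane anti | CC1(C)O[C@H]2[C@@H]3C(=O)C[C@@H]3C=C[C@H]2O1 | intermediate
8 | propanal | CCC=O | starting material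
9 | lithium enolate of 7 (C7–OLi, C7=C8; not isolated) | CC1(C)O[C@H]2[C@@H]3C(O[Li])=C[C@@H]3C=C[C@H]2O1 | intermediate
10 | 8-(1-hydroxypropyl)-4,5-(isopropylidenedioxy)bicyclo[4.2.0]oct-2-en-7-one, mixture at C8 and carbinol carbon | CC1(C)O[C@H]2[C@@H]3C(=O)C(C(O)CC)[C@@H]3C=C[C@H]2O1 | intermediate
11 | methanesulfonate of 10 (not isolated) | CC1(C)O[C@H]2[C@@H]3C(=O)C(C(OS(C)(=O)=O)CC)[C@@H]3C=C[C@H]2O1 | intermediate
12 | (E)-4,5-(isopropylidenedioxy)-8-propylidenebicyclo[4.2.0]oct-2-en-7-one | CC1(C)O[C@H]2[C@@H]3C(=O)/C(=C/CC)[C@@H]3C=C[C@H]2O1 | intermediate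
13 | 4,5-(isopropylidenedioxy)-8-endo-propylbicyclo[4.2.0]octan-7-one (propyl cis to the six-membered ring) | CC1(C)O[C@H]2[C@@H]3C(=O)[C@H](CCC)[C@@H]3CC[C@H]2O1 | intermediate
14 | methyl 2-iodobenzoate | COC(=O)c1ccccc1I | starting material
15 | [2-(methoxycarbonyl)phenyl]magnesium chloride (not isolated) | COC(=O)c1ccccc1[Mg]Cl | intermediate
16 | chloromagnesium alkoxide of the exo-aryl tertiary carbinol (not isolated) | CC1(C)O[C@H]2[C@@H]3[C@@](O[Mg]Cl)(c4ccccc4C(=O)OC)[C@H](CCC)[C@@H]3CC[C@H]2O1 | intermediate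
17 | 4,5-(isopropylidenedioxy)-8-endo-propyl-3'H-spiro[bicyclo[4.2.0]octane-7,1'-isobenzofuran]-3'-one, aryl exo, lactone O endo | CC1(C)O[C@H]2[C@@H]3[C@]4(OC(=O)c5ccccc54)[C@H](CCC)[C@@H]3CC[C@H]2O1 | intermediate
18 | 4,5-cis-dihydroxy-8-endo-propyl-3'H-spiro[bicyclo[4.2.0]octane-7,1'-isobenzofuran]-3'-one | O[C@H]1[C@@H]2[C@]3(OC(=O)c4ccccc43)[C@H](CCC)[C@@H]2CC[C@H]1O | intermediate
19 | 8-endo-propyl-3'H-spiro[bicyclo[4.2.0]octane-7,1'-isobenzofuran]-3',4,5-trione (α-diketone, not isolated) | O=C1[C@@H]2[C@]3(OC(=O)c4ccccc43)[C@H](CCC)[C@@H]2CCC1=O | intermediate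
20 | 4-hydroxy-8-endo-propyl-3'H-spiro[bicyclo[4.2.0]oct-3-ene-7,1'-isobenzofuran]-3',5-dione (diosphenol) | O=C1[C@@H]2[C@]3(OC(=O)c4ccccc43)[C@H](CCC)[C@@H]2CC=C1O | intermediate
21 | 3',5-dioxo-8-endo-propyl-3'H-spiro[bicyclo[4.2.0]oct-3-ene-7,1'-isobenzofuran]-4-yl trifluoromethanesulfonate | O=C1[C@@H]2[C@]3(OC(=O)c4ccccc43)[C@H](CCC)[C@@H]2CC=C1OS(=O)(=O)C(F)(F)F | intermediate
22 | pent-1-yne | CCCC#C | starting material
23 | 4-(pent-1-yn-1-yl)-8-endo-propyl-3'H-spiro[bicyclo[4.2.0]oct-3-ene-7,1'-isobenzofuran]-3',5-dione | O=C1[C@@H]2[C@]3(OC(=O)c4ccccc43)[C@H](CCC)[C@@H]2CC=C1C#CCCC | intermediate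
24 | lithium enolate from 1,4-reduction of 23 (C5–OLi, C4=C5; not isolated) | [Li]OC1=C(C#CCCC)CC[C@H]2[C@@H](CCC)[C@@]3(OC(=O)c4ccccc43)[C@@H]12 | intermediate
25 | 3'-oxo-4-(pent-1-yn-1-yl)-8-endo-propyl-3'H-spiro[bicyclo[4.2.0]oct-4-ene-7,1'-isobenzofuran]-5-yl trifluoromethanesulfonate | O=S(=O)(OC1=C(C#CCCC)CC[C@H]2[C@@H](CCC)[C@@]3(OC(=O)c4ccccc43)[C@@H]12)C(F)(F)F | intermediate
26 | carbon monoxide | [C-]#[O+] | starting material
27 | 2-(trimethylsilyl)ethyl 3'-oxo-4-(pent-1-yn-1-yl)-8-endo-propyl-3'H-spiro[bicyclo[4.2.0]oct-4-ene-7,1'-isobenzofuran]-5-carboxylate | C[Si](C)(C)CCOC(=O)C1=C(C#CCCC)CC[C@H]2[C@@H](CCC)[C@@]3(OC(=O)c4ccccc43)[C@@H]12 | intermediate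
28 | 3'-oxo-4-(pent-1-yn-1-yl)-8-endo-propyl-3'H-spiro[bicyclo[4.2.0]oct-4-ene-7,1'-isobenzofuran]-5-carboxylic acid | OC(=O)C1=C(C#CCCC)CC[C@H]2[C@@H](CCC)[C@@]3(OC(=O)c4ccccc43)[C@@H]12 | intermediate
29 | target CNP0248594.2: cyclobutane-fused (Z)-3-butylidene-4,5,6,7-tetrahydrophthalide spiro-linked to a phthalide, propyl on the four-membered ring | CCC/C=C1\OC(=O)C2=C1CC[C@H]1[C@@H](CCC)[C@@]3(OC(=O)c4ccccc43)[C@@H]21 | target

**Totals**
Total step count: 16. Longest linear sequence: 16 steps (from bromobenzene 1); the other carbon sources 4, 8, 14, 22 and 26 are bought.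

**Three steps most likely to fail, with fallbacks**

Step 3 (dichloroketene [2+2] on the acid-sensitive halodiene acetonide). The risks are decomposition of 3 by zinc salts and low reactivity of the bromodiene. The fallback puts the propyl group on the ketene and uses base-only ketene generation. It sets out from 3: 2-chloropentanoyl chloride and Et3N (hexane–Et2O, rt, syringe pump) give chloro(propyl)ketene F1, which cycloadds with the same regio- and facial sense to give 3-bromo-8-chloro-4,5-(isopropylidenedioxy)-8-propylbicyclo[4.2.0]oct-2-en-7-one F2 (C8 epimers). Bu3SnH/AIBN (PhMe, 90 °C) then removes chlorine and bromine, the planar α-keto radical taking hydrogen from the convex face, to give 4,5-(isopropylidenedioxy)-8-endo-propylbicyclo[4.2.0]oct-2-en-7-one F3. Hydrogenation of F3 (H2, Pd/C, EtOAc) comes back to the route at 13, so 6, 7, 10 and 12 are not needed.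

Step 8 (addition of the ester-bearing aryl Grignard to the hindered, enolisable cyclobutanone). The risks are enolisation with loss of the endo-propyl configuration and sluggish addition. The fallback separates C–C bond formation from lactone formation. It sets out from 13: 1-bromo-2-iodobenzene and iPrMgCl·LiCl (THF, −20 °C) give (2-bromophenyl)magnesium chloride F4, which adds with LaCl3·2LiCl to the convex face of 13 to give the tertiary carbinol 7-exo-(2-bromophenyl)-4,5-(isopropylidenedioxy)-8-endo-propylbicyclo[4.2.0]octan-7-ol F5. Pd-catalysed carbonylative lactonisation of F5 (CO 1 atm, Pd(OAc)2, dppf, Et3N, DMF, 90 °C) closes the phthalide and comes back to the route at 17.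

Step 13 (L-Selectride conjugate reduction and in-situ triflation). The risks are 1,2-reduction, attack on the lactone and slow O-triflation of the hindered enolate. The fallback separates reduction from triflation and avoids a basic enolate. It sets out from 23: Stryker's reagent, [(Ph3P)CuH]6, in wet benzene at rt reduces only the enone to the saturated ketone 4-(pent-1-yn-1-yl)-8-endo-propyl-3'H-spiro[bicyclo[4.2.0]octane-7,1'-isobenzofuran]-3',5-dione F6 (C4 epimers). Electrophilic enol triflation of F6 (Tf2O, 2,6-di-tert-butyl-4-methylpyridine, CH2Cl2, 0 °C) gives the more substituted, alkyne-conjugated enol triflate and comes back to the route at 25.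

Further compounds
F1 | step 3 | chloro(propyl)ketene | CCCC(Cl)=C=O
F2 | step 3 | 3-bromo-8-chloro-4,5-(isopropylidenedioxy)-8-propylbicyclo[4.2.0]oct-2-en-7-one (C8 epimers) | CC1(C)O[C@H]2[C@@H]3C(=O)C(Cl)(CCC)[C@@H]3C=C(Br)[C@H]2O1
F3 | step 3 | 4,5-(isopropylidenedioxy)-8-endo-propylbicyclo[4.2.0]oct-2-en-7-one | CC1(C)O[C@H]2[C@@H]3C(=O)[C@H](CCC)[C@@H]3C=C[C@H]2O1
F4 | step 8 | (2-bromophenyl)magnesium chloride | Brc1ccccc1[Mg]Cl
F5 | step 8 | 7-exo-(2-bromophenyl)-4,5-(isopropylidenedioxy)-8-endo-propylbicyclo[4.2.0]octan-7-ol | CC1(C)O[C@H]2[C@@H]3[C@@](O)(c4ccccc4Br)[C@H](CCC)[C@@H]3CC[C@H]2O1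
F6 | step 13 | 4-(pent-1-yn-1-yl)-8-endo-propyl-3'H-spiro[bicyclo[4.2.0]octane-7,1'-isobenzofuran]-3',5-dione (C4 epimers) | O=C1[C@@H]2[C@]3(OC(=O)c4ccccc43)[C@H](CCC)[C@@H]2CCC1C#CCCC
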